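- I started from time, and from the mean interval between two turnovers in the spring run. One turnover here means one J converted per D charged.

- spring: J 0.020 M; D 0.015 mol%; run made earlier
- flask: J 0.020 M; D 0.01 mol%

spring run (percent of the J charged)

| time / h | L / % | J / % |
|---|---|---|
| 1.00 | 1.3 | 99.0 |
| 2.00 | 0.1 | 97.5 |
| 3.00 | 3.8 | 95.9 |
| 4.00 | 7.7 | 95.3 |
| 5.00 | 6.3 | 92.5 |
| 6.00 | 7.2 | 91.8 |

(scatter of a reading: 1 percentage point)

- the numbers in the tables scatter with a standard deviation of 1 percentage point
- no earlier run changes the charge of D; that part of a forecast is a guess

* factor on the rate of making L when 10 % of the J are converted if D is charged twice over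
* factor on the rate when 10 % of the J are converted if D is charged at 0.001 mol% instead

- First rung: after 6.00 h the spring run read J at 91.8 %, so with 0.015 mol% of D each D charged had made on average about 547 turnovers, a mean of one every 0.659 min. This is a reading and carries the scatter of 1 percentage point.
- Next rung: the spring run stopped at that count, with J still falling.
- Last rung: I counted the turnovers owed per D charged to reach the conversion asked about, which I call the mark: the conversion divided by the loading, which is 1000 for 10 % at 0.01 mol%. The flask therefore owed more than the spring run had shown. At the spring pace it would arrive after 11.0 h, later than the last reading.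
- My own reckoning assumed the same pace per D at every charge, so the rate would follow the charge: a factor of 2 on doubling, and 0.100 at 0.001 mol%. No run varied D, so this was a guess.
- The forecast gave 1.9 and 0.1, saying “The default is first order in catalyst”. Its first factor stood lower than mine.

    D ⇌ Z (K = 2.36, k = 0.100 h⁻¹)
    J + Z → L + Z, rate k2*[J]^2.5*[Z]/(1 + ([J]/Kh2)^2.5) (21.4 mM, k = 2.42 × 10⁷ L²·⁵ mol⁻²·⁵ h⁻¹)
    2 Z → Q (k = 2.80 × 10⁵ L mol⁻¹ h⁻¹)

- The flask gave 1.58 on doubling and 0.130 at 0.001 mol%. At the mark, reached after 0.344 d, 31.5 % of the catalyst in the flask stood as Q. The 1000 turnovers per D charged took the flask that time, a mean of 121 h⁻¹. At 0.001 mol% the same count gives 10000 turnovers per D charged to the mark, and the rate per D charged at that mark stood at 1.30 times that of the flask.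

The runs were computed with constants of no real substance; scatter was added.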